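**Retrosynthetic overview**
1. Target 11 ⇒ (E)-vinyl iodide 10: the C15 carboxyl comes last, by hydroxycarbonylation (CO, H2O, Pd(OAc)2).
2. Key disconnection: the axial C3–OAc bond of 10 ⇒ equatorial 3-triflate 9 of β-hydroxy aldehyde 8 plus acetate. This C–O bond formation, with inversion, sets C3.
3. 8 ⇒ diol 7 (C19 oxidation) ⇒ alkyne 5 (methylalumination/iodination brings C16 and the 13E alkene) ⇒ aldehyde 4 ⇒ aldehyde 3 (exo-to-endo alkene shift).
4. 3 ⇒ andrographolide 1 by excision of the butenolide at C12=C13.
5. No ring is formed: rings A and B with C4, C5, C9 and C10 are taken intact from 1; only C3 is inverted.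

Assumption: andrographolide (bulk Andrographis extract; same C4/C5/C9/C10 configuration as the target, opposite at C3) is accepted as a cheap commercial starting material.

Labdane numbering is used: C3 carbinol; C4 bears C18 (CH3) and C19 (CH2OH/CHO, axial, cis to the C10 methyl C20); C17 is the C8 methyl; C16 is the C13 methyl.

**Step 1**
Reactants: 1 andrographolide
Product: 3 (3R,4R,5S,9R,10S)-3,19-dihydroxy-13,14,15,16-tetranorlabd-8(17)-en-12-al, via epoxy lactone 2 (not isolated)
Conditions: t-BuOOH, DBU (0.3 equiv), THF, 0 °C → rt; then H5IO6, THF–H2O, rt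
Reagents that add atoms: tert-butyl hydroperoxide CC(C)(C)OO (its oxygen is carried by 2 only); water O
Why: Weitz–Scheffer nucleophilic epoxidation touches only the electron-poor alkylidene lactone (the exocyclic C8=C17 alkene is inert to peroxide anion), and periodic acid then opens the epoxide at C12 and cleaves the glycol (Malaprade type) to the C12 aldehyde; no stereocentre of 3 is formed and the 1,3-diol is not a periodate substrate.

**Step 2**
Reactants: 3 (3R,4R,5S,9R,10S)-3,19-dihydroxy-13,14,15,16-tetranorlabd-8(17)-en-12-al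
Product: 4 (3R,4R,5S,9R,10S)-3,19-dihydroxy-13,14,15,16-tetranorlabd-7-en-12-al
Conditions: CoCl(salen) 3 mol % [salen = N,N'-bis(3,5-di-tert-butylsalicylidene)cyclohexane-1,2-diaminate], PhSiH3 6 mol %, benzene, rt
Reagents that add atoms: none
Why: Hydrogen-atom-transfer alkene isomerisation (Mukaiyama-type cobalt hydride, trivalent cobalt): H• adds to C17, and the tertiary C8 radical gives H• back from the less hindered C7–H rather than the C9–H flanked by C10 and the side chain, so the trisubstituted 7-ene forms; no stereocentre is made and C9 is untouched.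

**Step 3**
Reactants: 4 (3R,4R,5S,9R,10S)-3,19-dihydroxy-13,14,15,16-tetranorlabd-7-en-12-al
Product: 5 (3R,4R,5S,9R,10S)-14,15,16-trinorlabd-7-en-12-yne-3,19-diol
Conditions: dimethyl (1-diazo-2-oxopropyl)phosphonate, K2CO3, MeOH, 0 °C → rt
Reagents that add atoms: dimethyl (1-diazo-2-oxopropyl)phosphonate COP(=O)(OC)C(=[N+]=[N-])C(C)=O
Why: Seyferth–Gilbert homologation in the Ohira–Bestmann form converts the aldehyde into the terminal alkyne (adds C13) under mild base that leaves the free diol and the alkene alone; no stereocentre is formed.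

**Step 4**
Reactants: 5 (3R,4R,5S,9R,10S)-14,15,16-trinorlabd-7-en-12-yne-3,19-diol
Product: 7 (3R,4R,5S,9R,10S,13E)-14-iodo-15-norlabda-7,13-diene-3,19-diol, via alkenylalane 6 (not isolated)
Conditions: Me3Al (5 equiv), Cp2ZrCl2 (25 mol %), CH2Cl2, 0 °C → rt; then I2, THF, −30 °C
Reagents that add atoms: trimethylaluminium C[Al](C)C; iodine II
Why: Negishi zirconium-catalysed methylalumination adds CH3 (C16) and Al syn across the alkyne with Al on the terminal carbon, and iodinolysis with retention gives the 13E vinyl iodide; the hydroxyls ride through as aluminium alkoxides and the trisubstituted ring alkene does not react.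

**Step 5**
Reactants: 7 (3R,4R,5S,9R,10S,13E)-14-iodo-15-norlabda-7,13-diene-3,19-diol
Product: 8 (3R,4S,5S,9R,10S,13E)-3-hydroxy-14-iodo-15-norlabda-7,13-dien-19-al
Conditions: TEMPO (20 mol %), PhI(OAc)2, CH2Cl2, rt
Reagents that add atoms: none
Why: Nitroxyl/oxoammonium oxidation (Piancatelli–Margarita conditions) is selective for the primary C19 alcohol over the secondary C3 alcohol and stops at the aldehyde in dry CH2Cl2; the C4 descriptor changes only because the priorities change, and the aldehyde now also masks O19 for the next step.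

**Step 6**
Reactants: 8 (3R,4S,5S,9R,10S,13E)-3-hydroxy-14-iodo-15-norlabda-7,13-dien-19-al
Product: 10 (3S,4S,5S,9R,10S,13E)-3-acetoxy-14-iodo-15-norlabda-7,13-dien-19-al, via triflate 9 (not isolated)
Conditions: Tf2O, pyridine, CH2Cl2, −30 → 0 °C; then CsOAc, 18-crown-6, toluene, 40 °C
Reagents that add atoms: trifluoromethanesulfonic anhydride O=S(=O)(OS(=O)(=O)C(F)(F)F)C(F)(F)F (its triflyl group is carried by 9 only); caesium acetate CC(=O)[O-].[Cs+]
Why: Proposed new method: SN2 displacement by acetate of a secondary triflate next to a quaternary carbon, not yet shown because 4,4-disubstituted 3-sulfonates normally ionise, rearrange or eliminate; here the equatorial C3–OTf has no anti-periplanar β-hydrogen (E2 closed), the only aligned σ-bond (C4–C5) cannot migrate because that would place a cation beside the formyl group (ionisation and ring contraction closed), the axial C4 group eclipsing the leaving group is a small flat CHO instead of CH3, and crown-ether-freed acetate enters axially on the face opposite the C10 methyl and the formyl group past only H1ax/H5ax, so the new C3–O bond is axial (3S) by inversion; the closest known reaction type is the Lattrell–Dax and CsOAc/18-crown-6 inversion of hindered carbohydrate and steroid triflates.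

**Step 7**
Reactants: 10 (3S,4S,5S,9R,10S,13E)-3-acetoxy-14-iodo-15-norlabda-7,13-dien-19-al
Product: 11 (3S,4S,5S,9R,10S,13E)-3-acetoxy-19-oxolabda-7,13-dien-15-oic acid
Conditions: Pd(OAc)2 (5 mol %), dppf, CO (1 atm), KOAc, DMF–H2O, 50 °C
Reagents that add atoms: carbon monoxide [C-]#[O+]; water O
Why: Palladium-catalysed hydroxycarbonylation (Heck carbonylation: oxidative addition of zerovalent palladium, CO insertion, hydrolysis of the acyl complex) replaces iodine by CO2H with retention of the 13E geometry; the non-enolisable aldehyde and the hindered acetate survive the acetate buffer and no stereocentre is touched.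

**Compound list**
1 | andrographolide, (3R,4R,5S,9R,10S,12E,14S)-3,14,19-trihydroxylabda-8(17),12-dien-16,15-olide; 3-OH equatorial, 4-CH2OH axial and cis to the C10 methyl | O[C@@H]1CC[C@@]2(C)[C@H](C/C=C3/C(=O)OC[C@H]3O)C(=C)CC[C@@H]2[C@]1(C)CO | starting material
2 | epoxy lactone, 12,13-epoxy-12,13-dihydroandrographolide (epoxide diastereomers, configuration at C12/C13 of no consequence) | O[C@@H]1CC[C@@]2(C)[C@H](CC3OC34C(=O)OC[C@H]4O)C(=C)CC[C@@H]2[C@]1(C)CO | intermediate
3 | (3R,4R,5S,9R,10S)-3,19-dihydroxy-13,14,15,16-tetranorlabd-8(17)-en-12-al | O[C@@H]1CC[C@@]2(C)[C@H](CC=O)C(=C)CC[C@@H]2[C@]1(C)CO | intermediate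
4 | (3R,4R,5S,9R,10S)-3,19-dihydroxy-13,14,15,16-tetranorlabd-7-en-12-al | O[C@@H]1CC[C@@]2(C)[C@H](CC=O)C(C)=CC[C@@H]2[C@]1(C)CO | intermediate
5 | (3R,4R,5S,9R,10S)-14,15,16-trinorlabd-7-en-12-yne-3,19-diol | O[C@@H]1CC[C@@]2(C)[C@H](CC#C)C(C)=CC[C@@H]2[C@]1(C)CO | intermediate
6 | alkenylalane, (13E)-14-(dimethylalumanyl)-15-norlabda-7,13-diene-3,19-diol as its bis(dimethylaluminium) alkoxide | C[Al](C)O[C@@H]1CC[C@@]2(C)[C@H](CC/C(C)=C/[Al](C)C)C(C)=CC[C@@H]2[C@]1(C)CO[Al](C)C | intermediate
7 | (3R,4R,5S,9R,10S,13E)-14-iodo-15-norlabda-7,13-diene-3,19-diol | O[C@@H]1CC[C@@]2(C)[C@H](CC/C(C)=C/I)C(C)=CC[C@@H]2[C@]1(C)CO | intermediate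
8 | (3R,4S,5S,9R,10S,13E)-3-hydroxy-14-iodo-15-norlabda-7,13-dien-19-al; 3-OH equatorial, CHO axial | O[C@@H]1CC[C@@]2(C)[C@H](CC/C(C)=C/I)C(C)=CC[C@@H]2[C@]1(C)C=O | intermediate
9 | triflate, (3R,4S,5S,9R,10S,13E)-14-iodo-19-oxo-15-norlabda-7,13-dien-3-yl trifluoromethanesulfonate (equatorial OTf) | FC(F)(F)S(=O)(=O)O[C@@H]1CC[C@@]2(C)[C@H](CC/C(C)=C/I)C(C)=CC[C@@H]2[C@]1(C)C=O | intermediate
10 | (3S,4S,5S,9R,10S,13E)-3-acetoxy-14-iodo-15-norlabda-7,13-dien-19-al; 3-OAc axial | CC(=O)O[C@H]1CC[C@@]2(C)[C@H](CC/C(C)=C/I)C(C)=CC[C@@H]2[C@]1(C)C=O | intermediate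
11 | (3S,4S,5S,9R,10S,13E)-3-acetoxy-19-oxolabda-7,13-dien-15-oic acid (CNP0312710.1) | CC(=O)O[C@H]1CC[C@@]2(C)[C@H](CC/C(C)=C/C(=O)O)C(C)=CC[C@@H]2[C@]1(C)C=O | target

**Step count and risk**
Total step count: 7. Longest linear sequence: 7 (fully linear from 1).

The three steps most likely to fail:

Step 6, the proposed new inversion (risk: the neopentylic SN2 is too slow, so acetate attacks sulfur and returns 8, or a hydride shift and elimination take over). The fallback uses known chemistry, sets out from 8 and comes back at 10. Dess–Martin periodinane oxidises the C3 alcohol to the keto aldehyde F3. Me4NBH(OAc)3 in MeCN–AcOH at −20 °C first reduces the aldehyde and then, as the C19-bound alkoxyborohydride, delivers hydride to C3 from the face of C19 (Evans–Saksena directed reduction), giving the axial diol F4. TEMPO/PhI(OAc)2 re-oxidises only the primary alcohol to the hydroxy aldehyde F5. Ac2O, DMAP and pyridine then acetylate the axial alcohol to give 10.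

Step 1, the butenolide excision (risk: sluggish acid opening of the glycidic lactone, or base-induced loss of the 14-OH before the epoxide closes). The fallback sets out from 1 and comes back at 3. Activated MnO2 in acetone oxidises the allylic 14-OH to the 14-oxo lactone F1, a 3-alkylidene tetronic acid. Its doubly activated C12=C13 bond is then cut without an oxidant by hydrolytic retro-Knoevenagel scission in wet THF at pH 7, the tetronate being washed out with aqueous NaHCO3, which releases 3.

Step 2, the alkene shift (risk: competing C9–H abstraction giving the 8(9)-ene, or interference by the aldehyde). The fallback sets out from 3 and comes back at 5. The Seyferth–Gilbert homologation is run first, on the exocyclic alkene, to give the exocyclic-ene alkyne F2. The double bond is then moved by ionic protonation–deprotonation (TsOH·H2O cat., benzene, 60 °C; isomers separable on AgNO3-silica) instead of by radical hydrogen-atom transfer, giving 5.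

**Further compounds**
F1 | step 1 | 14-oxo lactone, (3R,4R,5S,9R,10S,12E)-3,19-dihydroxy-14-oxolabda-8(17),12-dien-16,15-olide | O[C@@H]1CC[C@@]2(C)[C@H](C/C=C3/C(=O)OCC3=O)C(=C)CC[C@@H]2[C@]1(C)CO
F2 | step 2 | exocyclic-ene alkyne, (3R,4R,5S,9R,10S)-14,15,16-trinorlabd-8(17)-en-12-yne-3,19-diol | O[C@@H]1CC[C@@]2(C)[C@H](CC#C)C(=C)CC[C@@H]2[C@]1(C)CO
F3 | step 6 | keto aldehyde, (4R,5S,9R,10S,13E)-14-iodo-3-oxo-15-norlabda-7,13-dien-19-al | O=C1CC[C@@]2(C)[C@H](CC/C(C)=C/I)C(C)=CC[C@@H]2[C@]1(C)C=O
F4 | step 6 | axial diol, (3S,4R,5S,9R,10S,13E)-14-iodo-15-norlabda-7,13-diene-3,19-diol | O[C@H]1CC[C@@]2(C)[C@H](CC/C(C)=C/I)C(C)=CC[C@@H]2[C@]1(C)CO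
F5 | step 6 | hydroxy aldehyde, (3S,4S,5S,9R,10S,13E)-3-hydroxy-14-iodo-15-norlabda-7,13-dien-19-al | O[C@H]1CC[C@@]2(C)[C@H](CC/C(C)=C/I)C(C)=CC[C@@H]2[C@]1(C)C=O
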